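Cuts (germacrane numbering: C1=C10 enoate, C4–C5 oxirane, C6–O/C7 lactone, C8 ester, C9 acetate): O9–Ac, then C9–C10 (the ten-membered ring), O8–acyl, the C4–C5 oxirane oxygen, C6–C7 together with O6–C12, C1=C10, C7–C11.
Forward order of rings: the side-chain oxirane (made in the acid) and the γ-lactone come first, the C4–C5 oxirane next, the C1–C10 carbocycle last. The fragments are neryl acetate (C1–C6, C15), glyceraldehyde (C7–C9), methyl acrylate (C11–C13) and a phosphorane (C10, C14).
Enabling feature: C9 is a carbinol on C10, the α-carbon of the C1=C10 enoate, with C2 and C9 cis on that alkene, so C9–C10 is the bond an alkenyl metal at C10 makes with a C9 aldehyde. The cis-oxirane (C3/C6 cis), the cis-fused lactone (C5/C8 cis) and the Z-iodoalkene fold the open chain so that C9 and C10 meet.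
Stereochemistry: C8 comes from (R)-glyceraldehyde acetonide, and C6/C7 are relayed from C8 in a closed allylindium transition state. C4/C5 follow from C6 by A(1,3)-controlled epoxidation of the Z-alkene inherited from neryl acetate. C9 is set in the ring closure, C2′ by Sharpless epoxidation, and the C1=C10 geometry by a Z-selective iodo-Wittig reaction.

Key step: step 15

Remark on the chemistry: the SMILES is taken literally, which gives 4R,5S,6R,7R,8S,9S,2′S, that is C3/C6 cis on the oxirane, H6/H7 cis at the lactone fusion, O8/O9 trans on the ring and C2/C9 cis on C1=C10 (E by the sequence rule); germacrane numbers are used for all intermediates.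

Step 1
Reactants: 1 neryl acetate
Product: 2 (4Z)-6-acetoxy-4-methylhex-4-enal
Conditions: O3 (1 equiv), CH2Cl2, −78 °C; then Me2S, −78 °C to rt
Reagents that add atoms: ozone [O-][O+]=O
Why: Ozonolysis with reductive work-up: one equivalent of ozone should cleave the electron-rich distal trisubstituted alkene ahead of the C4=C5 alkene, which the allylic acetate deactivates, so the Z geometry of C4=C5 is simply inherited and no stereocentre is formed.

Step 2
Reactants: 2 (4Z)-6-acetoxy-4-methylhex-4-enal; 3 methyl (triphenylphosphoranylidene)acetate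
Product: 5 methyl (2Z,6Z)-8-acetoxy-2-iodo-6-methylocta-2,6-dienoate, via iodo ylide 4 (not isolated)
Conditions: 3, NIS, CH2Cl2, −20 °C; then 2, −20 °C to rt
Reagents that add atoms: N-iodosuccinimide O=C1CCC(=O)N1I
Why: Wittig olefination with a stabilised α-iodo ylide, made in the flask by iodination of 3 and deprotonation by the succinimide anion, should place the ester trans to the chain and thus give the (Z)-α-iodoenoate in which iodine (the later C9) and C2 are cis.

Step 3
Reactants: 5 methyl (2Z,6Z)-8-acetoxy-2-iodo-6-methylocta-2,6-dienoate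
Product: 6 methyl (2Z,6Z)-8-hydroxy-2-iodo-6-methylocta-2,6-dienoate
Conditions: K2CO3 (cat.), MeOH, 0 °C
Reagents that add atoms: none
Why: Carbonate-catalysed transesterification removes the allylic acetate, while exchange at the conjugated methyl ester is degenerate and the short, cold exposure should spare the iodoacrylate from conjugate addition.

Step 4
Reactants: 6 methyl (2Z,6Z)-8-hydroxy-2-iodo-6-methylocta-2,6-dienoate
Product: 7 methyl (2Z,6Z)-2-iodo-6-methyl-8-oxoocta-2,6-dienoate
Conditions: TEMPO (cat.), PhI(OAc)2, MeCN/pH 7 buffer, 0 °C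
Reagents that add atoms: none
Why: Oxoammonium (TEMPO/PhI(OAc)2) oxidation of a primary allylic alcohol runs near neutrality, conditions under which neral-type Z-enals keep their geometry.

Step 5
Reactants: 8 (R)-2,2-dimethyl-1,3-dioxolane-4-carbaldehyde; 9 methyl acrylate
Product: 10 methyl 2-{hydroxy[(4R)-2,2-dimethyl-1,3-dioxolan-4-yl]methyl}prop-2-enoate (both carbinol epimers)
Conditions: DABCO, dioxane/H2O, rt
Reagents that add atoms: none
Why: The Morita–Baylis–Hillman reaction joins C7 to C11; the new carbinol centre forms as a mixture that does not matter because C7 becomes sp2 in step 6, and C8 comes unchanged from the chiral pool.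

Step 6
Reactants: 10 methyl 2-{hydroxy[(4R)-2,2-dimethyl-1,3-dioxolan-4-yl]methyl}prop-2-enoate
Product: 11 methyl (2Z)-2-(bromomethyl)-3-[(4S)-2,2-dimethyl-1,3-dioxolan-4-yl]prop-2-enoate
Conditions: NBS, Me2S, CH2Cl2, 0 °C to rt
Reagents that add atoms: N-bromosuccinimide O=C1CCC(=O)N1Br
Why: Allylic bromination with transposition (SN2′ attack of bromide on the alkoxysulfonium salt from NBS/Me2S) should give the Z-bromide with C8 trans to the ester under non-acidic conditions that keep the acetonide.

Step 7
Reactants: 7 methyl (2Z,6Z)-2-iodo-6-methyl-8-oxoocta-2,6-dienoate; 11 methyl (2Z)-2-(bromomethyl)-3-[(4S)-2,2-dimethyl-1,3-dioxolan-4-yl]prop-2-enoate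
Product: 13 methyl (2Z,6Z)-7-{(2S,3S)-3-[(4S)-2,2-dimethyl-1,3-dioxolan-4-yl]-4-methylidene-5-oxooxolan-2-yl}-2-iodo-6-methylhepta-2,6-dienoate (cis-lactone; 6S,7S,8S), via hydroxy ester 12 (not isolated)
Conditions: In powder, THF/H2O 1:1, rt; extraction; PPTS (cat.), toluene, 45 °C
Reagents that add atoms: none
Why: Barbier-type 2-(alkoxycarbonyl)allylation followed by acid-catalysed lactonisation: in the Z-allylindium, A(1,3) strain keeps H8 in the alkene plane and O8 can bind indium, so the aldehyde should be delivered through a closed chair to the O8 face of C7 with its alkenyl group equatorial, which sets 6,7-syn (cis-lactone) and relays C8 to C7 and C6, the vinyl iodide and the enal geometry being inert to indium in aqueous THF.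

Step 8
Reactants: 13 lactone acetonide
Product: 14 methyl (2Z,6Z)-7-{(2S,3R)-3-[(1S)-1,2-dihydroxyethyl]-4-methylidene-5-oxooxolan-2-yl}-2-iodo-6-methylhepta-2,6-dienoate (6S,7R,8S)
Conditions: AcOH/THF/H2O 3:1:1, 40 °C
Reagents that add atoms: none
Why: Mild acid-catalysed acetal hydrolysis frees O8 and O9 before any acid-labile oxirane is present and touches no stereocentre.

Step 9
Reactants: 14 lactone diol
Product: 15 9-O-triethylsilyl ether of 14 (C8–OH free; 6S,7R,8S)
Conditions: TESCl (1.05 equiv), imidazole, CH2Cl2, −40 °C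
Reagents that add atoms: chlorotriethylsilane CC[Si](Cl)(CC)CC
Why: Silylation under steric control takes the primary C9 hydroxyl and leaves the hindered secondary C8 hydroxyl free for acylation.

Step 10
Reactants: 16 2-methylprop-2-en-1-ol
Product: 17 (R)-(2-methyloxiran-2-yl)methanol
Conditions: Ti(OiPr)4 (cat.), D-(−)-DIPT (cat.), t-BuOOH, 4 Å MS, CH2Cl2, −20 °C
Reagents that add atoms: tert-butyl hydroperoxide CC(C)(C)OO
Why: Sharpless asymmetric epoxidation, in which the D-(−)-tartrate catalyst delivers oxygen to the alkene face that gives the R epoxy alcohol and thereby sets C2′.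

Step 11
Reactants: 17 (R)-(2-methyloxiran-2-yl)methanol
Product: 18 (S)-2-methyloxirane-2-carboxylic acid
Conditions: RuCl3 (cat.), NaIO4, MeCN/EtOAc/H2O, 0 °C to rt
Reagents that add atoms: water O
Why: Ruthenium tetroxide-catalysed oxidation takes the primary alcohol to the acid without touching the quaternary centre, whose descriptor changes from R to S only because the priorities change.

Step 12
Reactants: 15 9-O-triethylsilyl ether; 18 (S)-2-methyloxirane-2-carboxylic acid
Product: 19 8-O-[(2S)-2-methyloxirane-2-carbonyl] ester of 15 (6S,7S,8S,2′S)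
Conditions: DCC, DMAP (cat.), CH2Cl2, 0 °C to rt
Reagents that add atoms: none
Why: Steglich esterification forms the O8–acyl bond at the carbonyl carbon, so C8 and C2′ are retained and the oxirane of the acid is not opened.

Step 13
Reactants: 19 8-O-acyl 9-O-silyl lactone
Product: 20 4,5-cis-epoxide of 19 (4R,5S,6R,7R,8S,2′S)
Conditions: m-CPBA, CH2Cl2/pH 7 phosphate buffer, 0 °C
Reagents that add atoms: 3-chloroperbenzoic acid OOC(=O)c1cccc(Cl)c1
Why: Prilezhaev epoxidation picks the only electron-rich alkene, and because A(1,3) strain between C3H2 and C6 holds H6 in the alkene plane, the peracid should approach from the face flanked by O6 and away from C7 with its cis side chain, giving the cis-oxirane 4R,5S (threo to O6).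

Step 14
Reactants: 20 epoxy lactone silyl ether
Product: 21 seco aldehyde (C9 aldehyde, C10 alkenyl iodide; 4R,5S,6R,7S,8S,2′S)
Conditions: (COCl)2, DMSO, CH2Cl2, −78 to −40 °C; then Et3N, −78 to 0 °C
Reagents that add atoms: none
Why: Swern oxidation applied directly to a primary triethylsilyl ether (activated DMSO displaces the silyl group and the alkoxysulfonium ylide collapses to the aldehyde) avoids a free C9 hydroxyl next to the O8 ester and with it acyl migration, and the cold amine step should keep C8 intact.

Step 15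
Reactants: 21 seco aldehyde
Product: 22 macrocyclic 9-alcohol (9-deacetyl target; 4R,5S,6R,7R,8S,9S,2′S)
Conditions: CrCl2 (15 equiv), NiCl2 (cat.), degassed DMSO/THF, slow addition of 21 to about 2 mM, rt; aqueous work-up
Reagents that add atoms: none
Why: Ni(0), formed from NiCl2 by Cr(II), inserts into the C10–I bond, the alkenyl group passes to Cr(III), and the alkenylchromium adds to the chromium-bound C9 aldehyde to form C9–C10. The closest known reaction type is the intramolecular Nozaki–Hiyama–Kishi closure of ten-membered lactones and carbocycles, germacranolide rings included, from alkenyl iodide–aldehydes. The ring closes in the 10-exo-trig mode (C=O exocyclic) with C1=C10 inside the ring and its geometry (C2 cis to the new bond) retained from the Z-iodide, a trans-in-ring alkene being out of reach for a chain that already holds the cis-oxirane and the cis-lactone. C9 is controlled by the forming ring: with a gauche C7–C8–C9–C10 torsion, the C8–O8 bond anti to the incoming C10 and the chromium-bound carbonyl oxygen anti to C7 and pointing outward, both oxygens become peripheral (pseudo-equatorial), which is the 8,9-trans arrangement, 9S. The step needs chemoselectivity (only C–I is activated and only the aldehyde is attacked, since the lactone, two esters, two oxiranes and two acrylate units are inert to organochromium(III)) and cyclisation over oligomerisation, which slow addition at high dilution and the U-shape imposed by the three cis elements should secure. O9 is born free while O8 is already acylated, so the two ester positions never have to be told apart.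

Step 16
Reactants: 22 macrocyclic 9-alcohol
Product: 23 target compound CNP0274195.1
Conditions: Ac2O, pyridine, DMAP (cat.), CH2Cl2, 0 °C
Reagents that add atoms: acetic anhydride CC(=O)OC(C)=O
Why: DMAP-catalysed acylation of the free allylic C9 hydroxyl proceeds with retention and completes the target.

Compound list
1 | neryl acetate, (2Z)-3,7-dimethylocta-2,6-dien-1-yl acetate | CC(C)=CCC/C(C)=C\COC(C)=O | starting material
2 | (4Z)-6-acetoxy-4-methylhex-4-enal | O=CCC/C(C)=C\COC(C)=O | intermediate
3 | methyl (triphenylphosphoranylidene)acetate | COC(=O)C=P(c1ccccc1)(c1ccccc1)c1ccccc1 | starting material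
4 | methyl iodo(triphenylphosphoranylidene)acetate (iodo ylide) | COC(=O)C(I)=P(c1ccccc1)(c1ccccc1)c1ccccc1 | intermediate
5 | methyl (2Z,6Z)-8-acetoxy-2-iodo-6-methylocta-2,6-dienoate | COC(=O)/C(I)=C/CC/C(C)=C\COC(C)=O | intermediate
6 | methyl (2Z,6Z)-8-hydroxy-2-iodo-6-methylocta-2,6-dienoate | COC(=O)/C(I)=C/CC/C(C)=C\CO | intermediate
7 | methyl (2Z,6Z)-2-iodo-6-methyl-8-oxoocta-2,6-dienoate | COC(=O)/C(I)=C/CC/C(C)=C\C=O | intermediate
8 | (R)-2,2-dimethyl-1,3-dioxolane-4-carbaldehyde | O=C[C@H]1COC(C)(C)O1 | starting material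
9 | methyl acrylate | C=CC(=O)OC | starting material
10 | methyl 2-{hydroxy[(4R)-2,2-dimethyl-1,3-dioxolan-4-yl]methyl}prop-2-enoate, carbinol epimers | C=C(C(=O)OC)C(O)[C@H]1COC(C)(C)O1 | intermediate
11 | methyl (2Z)-2-(bromomethyl)-3-[(4S)-2,2-dimethyl-1,3-dioxolan-4-yl]prop-2-enoate | COC(=O)/C(CBr)=C/[C@H]1COC(C)(C)O1 | intermediate
12 | methyl (2Z,6Z,8S,9S)-9-[(4S)-2,2-dimethyl-1,3-dioxolan-4-yl]-8-hydroxy-2-iodo-10-(methoxycarbonyl)-6-methylundeca-2,6,10-trienoate (hydroxy ester, 6,7-syn) | C=C(C(=O)OC)[C@@H]([C@@H](O)/C=C(/C)CC/C=C(\I)C(=O)OC)[C@H]1COC(C)(C)O1 | intermediate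
13 | cis-lactone acetonide (6S,7S,8S), name as in step 7 | C=C1C(=O)O[C@@H](/C=C(/C)CC/C=C(\I)C(=O)OC)[C@H]1[C@H]2COC(C)(C)O2 | intermediate
14 | cis-lactone 8,9-diol (6S,7R,8S), name as in step 8 | C=C1C(=O)O[C@@H](/C=C(/C)CC/C=C(\I)C(=O)OC)[C@H]1[C@H](O)CO | intermediate
15 | 9-O-triethylsilyl ether of 14 (6S,7R,8S) | C=C1C(=O)O[C@@H](/C=C(/C)CC/C=C(\I)C(=O)OC)[C@H]1[C@H](O)CO[Si](CC)(CC)CC | intermediate
16 | 2-methylprop-2-en-1-ol | C=C(C)CO | starting material
17 | (R)-(2-methyloxiran-2-yl)methanol | OC[C@]1(C)CO1 | intermediate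
18 | (S)-2-methyloxirane-2-carboxylic acid | OC(=O)[C@]1(C)CO1 | intermediate
19 | 8-O-[(2S)-2-methyloxirane-2-carbonyl]-9-O-triethylsilyl lactone (6S,7S,8S,2′S) | C=C1C(=O)O[C@@H](/C=C(/C)CC/C=C(\I)C(=O)OC)[C@H]1[C@H](OC(=O)[C@]2(C)CO2)CO[Si](CC)(CC)CC | intermediate
20 | 4,5-cis-epoxide of 19 (4R,5S,6R,7R,8S,2′S) | C=C1C(=O)O[C@@H]([C@@H]2O[C@]2(C)CC/C=C(\I)C(=O)OC)[C@H]1[C@H](OC(=O)[C@]2(C)CO2)CO[Si](CC)(CC)CC | intermediate
21 | seco aldehyde: C9 aldehyde and C10 (Z)-alkenyl iodide (4R,5S,6R,7S,8S,2′S) | C=C1C(=O)O[C@@H]([C@@H]2O[C@]2(C)CC/C=C(\I)C(=O)OC)[C@H]1[C@H](OC(=O)[C@]2(C)CO2)C=O | intermediate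
22 | macrocyclic 9-alcohol, 9-deacetyl target (4R,5S,6R,7R,8S,9S,2′S) | C=C1C(=O)O[C@@H]2[C@H]1[C@H](OC(=O)[C@]1(C)CO1)[C@@H](O)/C(C(=O)OC)=C\CC[C@@]1(C)O[C@@H]21 | intermediate
23 | CNP0274195.1 (4R,5S,6R,7R,8S,9S,2′S) | C=C1C(=O)O[C@@H]2[C@H]1[C@H](OC(=O)[C@]1(C)CO1)[C@@H](OC(C)=O)/C(C(=O)OC)=C\CC[C@@]1(C)O[C@@H]21 | target

Total step count: 16. Longest linear sequence: 12 (steps 1–4, 7–9, 12–16).

Steps most likely to fail

1. Step 15.
Process: addition to the other face of the aldehyde, as the open-chain 1,2-induction model (carbonyl oxygen turned towards C7) would favour, so that the 9R carbinol forms.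
Fallback: it sets out from 21 and comes back at 23. The closure is run as before. The 9R alcohol F1 is then not acylated with retention but submitted to a Mitsunobu reaction (AcOH, PPh3, DIAD, toluene, 0 °C). Acetate displaces the activated allylic oxygen with inversion, so the C9–O bond rather than the O–acyl bond is formed and 23 results directly.

2. Step 7.
Process: delivery of the aldehyde to the face of C7 anti to the C8–O bond, which would give C6 and C7 with the wrong sense relative to C8.
Fallback: it sets out from 7 and comes back at 19. That sense of induction is accepted and C8 is corrected later.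
- Commercial (S)-2,2-dimethyl-1,3-dioxolane-4-carbaldehyde is taken through the chemistry of steps 5 and 6 to the Morita–Baylis–Hillman adduct F2 and the Z-bromide F3.
- Indium coupling with 7 gives the 8-epi hydroxy ester F4 and, after lactonisation, the 8-epi lactone acetonide F5, which has C6 and C7 as in 13.
- Hydrolysis gives the 8-epi diol F6 and silylation gives the 8-epi silyl ether F7.
- A Mitsunobu esterification of F7 with 18 (PPh3, DIAD, THF, 0 °C) inverts C8 while it installs the ester, giving 19.

3. Step 13.
Process: reversed facial selectivity, since no hydroxyl group guides the peracid.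
Fallback: it sets out from 19 and comes back at 20. NBS in aqueous DME gives the bromohydrin F8, with the bromonium ion on the face that electrophiles prefer and water attacking tertiary C4 from the other face. K2CO3 in acetone then closes the oxirane by SN2 displacement of bromide at C5, which puts the oxygen on the face opposite to the one the peracid chose.

Further compounds
F1 | step 15 | 9R alcohol, 9-epimer of 22 | C=C1C(=O)O[C@@H]2[C@H]1[C@H](OC(=O)[C@]1(C)CO1)[C@H](O)/C(C(=O)OC)=C\CC[C@@]1(C)O[C@@H]21
F2 | step 7 | methyl 2-{hydroxy[(4S)-2,2-dimethyl-1,3-dioxolan-4-yl]methyl}prop-2-enoate, carbinol epimers | C=C(C(=O)OC)C(O)[C@@H]1COC(C)(C)O1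
F3 | step 7 | methyl (2Z)-2-(bromomethyl)-3-[(4R)-2,2-dimethyl-1,3-dioxolan-4-yl]prop-2-enoate | COC(=O)/C(CBr)=C/[C@@H]1COC(C)(C)O1
F4 | step 7 | 8-epimer of hydroxy ester 12 | C=C(C(=O)OC)[C@@H]([C@@H](O)/C=C(/C)CC/C=C(\I)C(=O)OC)[C@@H]1COC(C)(C)O1
F5 | step 7 | 8-epimer of lactone acetonide 13 | C=C1C(=O)O[C@@H](/C=C(/C)CC/C=C(\I)C(=O)OC)[C@H]1[C@@H]2COC(C)(C)O2
F6 | step 7 | 8-epimer of diol 14 | C=C1C(=O)O[C@@H](/C=C(/C)CC/C=C(\I)C(=O)OC)[C@H]1[C@@H](O)CO
F7 | step 7 | 8-epimer of silyl ether 15 | C=C1C(=O)O[C@@H](/C=C(/C)CC/C=C(\I)C(=O)OC)[C@H]1[C@@H](O)CO[Si](CC)(CC)CC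
F8 | step 13 | 5-bromo-4-hydroxy bromohydrin of 19 | C=C1C(=O)O[C@@H]([C@@H](Br)[C@](C)(O)CC/C=C(\I)C(=O)OC)[C@H]1[C@H](OC(=O)[C@]2(C)CO2)CO[Si](CC)(CC)CC
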